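## Retrosynthetic overview

- **Feature.** In the oxolane (O1, C2 4-hydroxyphenyl, C3 aroyl, C4 4-hydroxybenzyl, C5 2,4-dihydroxyphenyl), C2 is a methine between O1 and an electron-rich arene. It lies 1,5 to C3, and the exocyclic carbonyl on C3 can hold a diazo carbon, so C2–C3 is cut as a carbene C–H insertion.
- **End game.** Target ⇒ hexabenzyl ketone ⇒ Weinreb amide + 2,4-bis(benzyloxy)phenyllithium. The aroyl group travels through the carbene step as a methyl ester, so no ortho-alkoxyaryl ketone sits beside the carbene.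
- **Ring formation.** All-trans oxolane ester ⇒ acyclic alpha-diazo ester whose C5 oxygen carries the 4-(benzyloxy)benzyl group that becomes C2 and its aryl. This C2–C3 closure forms the only ring made in the route; the four arene rings are bought.
- **Precursor.** Diazo ester ⇒ deacylative diazo transfer (a plain ester CH2 needs acyl activation) ⇒ Arndt–Eistert homologation ⇒ imidate etherification ⇒ auxiliary-controlled anti-aldol forming C4–C5.
- **Stereochemical plan.** The aldol fixes C4 and C5, the insertion sets C2 against them, and C3 is settled by enolate equilibration to the array with every vicinal pair trans.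

Key step: step 9

Remark: oxolane numbering (O1, C2–C5) is used for these atoms from the first step on. The MgCl2-chelated Z-enolate of the (S)-4-benzyl imide is taken to react on the face remote from the auxiliary's benzyl group, the sense that gives the (2R,3S) anti-aldol needed here.

## Route

Step 1
Reactants: 1 3-[4-(benzyloxy)phenyl]propanoic acid; 2 (S)-4-benzyl-1,3-oxazolidin-2-one
Product: 4 (S)-4-benzyl-3-{3-[4-(benzyloxy)phenyl]propanoyl}-1,3-oxazolidin-2-one, via mixed pivalic anhydride 3 (not isolated)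
Conditions: t-BuCOCl, Et3N, THF, −20 °C; then LiCl, 2, −20 °C → rt
Reagents that add atoms: none
Why: N-acylation of the oxazolidinone through a mixed anhydride, in which LiCl activates the carbamate nitrogen so that no strong base is needed, attack goes to the less hindered acyl carbon and no stereocentre is formed.

Step 2
Reactants: 4 imide; 5 2,4-bis(benzyloxy)benzaldehyde
Product: 7 (S)-4-benzyl-3-{(2R,3S)-2-[4-(benzyloxy)benzyl]-3-[2,4-bis(benzyloxy)phenyl]-3-hydroxypropanoyl}-1,3-oxazolidin-2-one (anti-aldol), via O-trimethylsilyl aldol adduct 6 (not isolated)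
Conditions: MgCl2 (0.2 equiv), Et3N, TMSCl, EtOAc, rt; then Et3N·3HF, THF, 0 °C
Reagents that add atoms: none
Why: MgCl2-catalysed anti-aldol of an N-acyloxazolidinone, in which the chelated Z-enolate is attacked by the non-enolisable aryl aldehyde on the face away from the auxiliary's benzyl group through a boat-like transition state, TMSCl traps the aldolate so the addition is not reversed, C4 (2R) and C5 (3S) are set together, and mildly acidic fluoride frees the carbinol without ionising the electron-rich benzylic C–O bond.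

Step 3
Reactants: 8 4-(benzyloxy)benzyl alcohol
Product: 9 4-(benzyloxy)benzyl 2,2,2-trichloroacetimidate
Conditions: Cl3CCN, DBU (cat.), CH2Cl2, 0 °C
Reagents that add atoms: trichloroacetonitrile, N#CC(Cl)(Cl)Cl
Why: Base-catalysed addition of the alcohol to the nitrile (trichloroacetimidate formation), the standard activation of 4-alkoxybenzyl alcohols, with no stereocentre involved.

Step 4
Reactants: 7 anti-aldol; 9 imidate
Product: 10 (S)-4-benzyl-3-{(2R,3S)-2-[4-(benzyloxy)benzyl]-3-[2,4-bis(benzyloxy)phenyl]-3-{[4-(benzyloxy)benzyl]oxy}propanoyl}-1,3-oxazolidin-2-one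
Conditions: La(OTf)3 (5 mol %), toluene, 0 °C → rt
Reagents that add atoms: none
Why: Acid-catalysed trichloroacetimidate O-alkylation, in which the imidate gives up its 4-alkoxybenzyl group far more readily than the C5 carbinol ionises (its cation would sit next to the acyl-bearing C4), so catalytic La(OTf)3 suffices, base-induced retro-aldol is avoided and the C5–O bond, and with it C5, is left alone.

Step 5
Reactants: 10 ether imide
Product: 11 (2R,3S)-2-[4-(benzyloxy)benzyl]-3-[2,4-bis(benzyloxy)phenyl]-3-{[4-(benzyloxy)benzyl]oxy}propanoic acid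
Conditions: LiOH, H2O2, THF–H2O, 0 °C; Na2SO3; 1 M HCl to pH 4, 0 °C
Reagents that add atoms: hydrogen peroxide, OO
Why: Hydroperoxide cleavage of the N-acyloxazolidinone, in which the small alpha-effect nucleophile attacks the exocyclic carbonyl at 0 °C, conditions under which C4 should not epimerise and the beta-alkoxy group should not be eliminated.

Step 6
Reactants: 11 acid
Product: 13 (3R,4S)-3-[4-(benzyloxy)benzyl]-4-[2,4-bis(benzyloxy)phenyl]-4-{[4-(benzyloxy)benzyl]oxy}-1-diazobutan-2-one, via isobutyl carbonic anhydride 12 (not isolated)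
Conditions: i-BuOCOCl, N-methylmorpholine, THF, −20 °C; then CH2N2, Et2O, 0 °C → rt
Reagents that add atoms: diazomethane, C=[N+]=[N-]
Why: First half of the Arndt–Eistert homologation, the acylation of diazomethane by a mixed carbonic anhydride made with a weak base in the cold, which avoids an acid chloride and HCl and keeps C4 and the benzylic ethers intact.

Step 7
Reactants: 13 diazoketone
Product: 15 methyl (3S,4S)-3-[4-(benzyloxy)benzyl]-4-[2,4-bis(benzyloxy)phenyl]-4-{[4-(benzyloxy)benzyl]oxy}butanoate, via ketene 14 (not isolated)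
Conditions: AgO2CPh (10 mol %), Et3N, MeOH–THF, rt, dark
Reagents that add atoms: methanol, CO
Why: Wolff rearrangement, in which C4 migrates to the diazo carbon with retention (the descriptor changes only through priorities) and methanol traps the ketene, as is routine for beta-benzyloxy diazoketones.

Step 8
Reactants: 15 homologated ester
Product: 17 methyl (3S,4S)-3-[4-(benzyloxy)benzyl]-4-[2,4-bis(benzyloxy)phenyl]-4-{[4-(benzyloxy)benzyl]oxy}-2-diazobutanoate, via 2-trifluoroacetyl ester 16 (not isolated)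
Conditions: LiN(SiMe3)2, THF, −78 °C; CF3CO2CH2CF3; aq NH4Cl; then 4-AcNHC6H4SO2N3, Et3N, H2O (1 equiv), MeCN, rt
Reagents that add atoms: 4-acetamidobenzenesulfonyl azide, CC(=O)Nc1ccc(cc1)S(=O)(=O)N=[N+]=[N-]
Why: Deacylative Regitz-type diazo transfer, in which C3 is first trifluoroacetylated through its lithium enolate because a plain ester CH2 is too weakly acidic, the 1,3-dicarbonyl then accepts the diazo group under Et3N with loss of the trifluoroacetyl group to the sulfonamide, and C4 and C5 stay untouched since the only leaving group is gamma to the enolate.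

Step 9
Reactants: 17 diazo ester
Product: 19 methyl (2S,3S,4S,5S)-4-[4-(benzyloxy)benzyl]-5-[2,4-bis(benzyloxy)phenyl]-2-[4-(benzyloxy)phenyl]oxolane-3-carboxylate (all-trans), via C3-epimeric oxolane ester 18 (not isolated)
Conditions: Rh2(O2CCPh3)4 (1 mol %), CH2Cl2 (0.01 M), −78 → −20 °C; concentrate; then NaOMe (0.3 equiv), MeOH–THF, rt
Reagents that add atoms: none
Why: Rh2(O2CCPh3)4 takes N2 out of 17, and the electrophilic C3 carbene draws hydride character from one C2–H bond of the arylmethyl ether in a concerted, asynchronous three-centre event that forms C2–C3 and C3–H with retention at C2 and releases the catalyst. The closest known reaction type is the rhodium-carbenoid 1,5 C–H insertion of alpha-alkyl alpha-diazo esters next to an ether oxygen, which gives 2,3,5-substituted oxolanes. The ring closes in the 1,5 mode (ring atoms C3–C4–C5–O1–C2, six centres counting the migrating hydrogen), whereas the other reachable sites would give a cyclopropane at C5–H, a seven-membered ring at the ortho OCH2Ph, or indanes at arene positions that are meta to every oxygen and so not activated. C2 is controlled by the triphenylacetate wall, the largest group on C3: C4 and C2 both turn their hydrogens toward rhodium, which places the C2 aryl on the ring face of the C4 benzyl group and therefore trans to the C5 aryl fixed by the aldol. C3 should first emerge with the ester cis to both neighbours (18), and catalytic methoxide then equilibrates this enolisable centre to the 2,3-trans-3,4-trans ester 19. The step needs C2–H insertion to beat the 1,2-hydride shift from the tertiary C4–H and ylide formation at the ortho benzyloxy oxygen; this is secured by the double activation of C2–H by O1 and the 4-alkoxyphenyl ring, by the C4–H being held in the carbene plane by the bulky carboxylates at low temperature, and by the low nucleophilicity of an aryl ether oxygen that could only close a six-membered ylide.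

Step 10
Reactants: 19 all-trans ester
Product: 20 (2S,3S,4S,5S)-4-[4-(benzyloxy)benzyl]-5-[2,4-bis(benzyloxy)phenyl]-2-[4-(benzyloxy)phenyl]oxolane-3-carboxylic acid
Conditions: LiOH, THF–MeOH–H2O, 40 °C; 1 M HCl to pH 4, 0 °C
Reagents that add atoms: lithium hydroxide, [Li+].[OH-]
Why: Ester saponification, in which the pseudo-equatorial methyl ester is open to hydroxide, C3 already holds its thermodynamic configuration so enolisation is harmless, and ring opening by beta-elimination of O1 is the reverse of a 5-endo-trig addition and hence stereoelectronically slow.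

Step 11
Reactants: 20 acid
Product: 22 (2S,3S,4S,5S)-4-[4-(benzyloxy)benzyl]-5-[2,4-bis(benzyloxy)phenyl]-2-[4-(benzyloxy)phenyl]-N-methoxy-N-methyloxolane-3-carboxamide, via acyl imidazolide 21 (not isolated)
Conditions: 1,1'-carbonyldiimidazole, CH2Cl2, rt; then MeNHOMe·HCl, rt
Reagents that add atoms: N,O-dimethylhydroxylamine hydrochloride, CNOC.Cl
Why: Weinreb amide formation through the acyl imidazolide under near-neutral conditions that spare the benzylic ethers, any enolisation at C3 returning the trans,trans isomer.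

Step 12
Reactants: 23 4-bromoresorcinol
Product: 24 2,4-bis(benzyloxy)-1-bromobenzene
Conditions: BnBr, K2CO3, DMF, 60 °C
Reagents that add atoms: benzyl bromide, BrCc1ccccc1
Why: Williamson ether synthesis on both phenols, the aryl bromide being inert to K2CO3.

Step 13
Reactants: 22 Weinreb amide; 24 aryl bromide
Product: 26 [2,4-bis(benzyloxy)phenyl]{(2S,3S,4S,5S)-4-[4-(benzyloxy)benzyl]-5-[2,4-bis(benzyloxy)phenyl]-2-[4-(benzyloxy)phenyl]oxolan-3-yl}methanone, via 2,4-bis(benzyloxy)phenyllithium 25 (not isolated)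
Conditions: 24, n-BuLi, THF, −78 °C; then 22, −78 → −20 °C; aq NH4Cl
Reagents that add atoms: none
Why: Weinreb ketone synthesis, in which bromine–lithium exchange at −78 °C outruns benzylic deprotonation, the aryllithium adds only once because the chelated tetrahedral adduct lasts until the quench, and that adduct also shields C3 from enolisation.

Step 14
Reactants: 26 hexabenzyl ketone
Product: 27 (2,4-dihydroxyphenyl)[(2S,3S,4S,5S)-5-(2,4-dihydroxyphenyl)-4-(4-hydroxybenzyl)-2-(4-hydroxyphenyl)oxolan-3-yl]methanone (CNP0181717.2)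
Conditions: H2 (1 atm), Pd/C (10 wt %), pyridine (0.5 equiv), EtOAc–THF, rt, stopped at six equivalents of H2
Reagents that add atoms: none
Why: Catalytic hydrogenolysis, in which aryl benzyl ethers are cleaved on Pd/C much faster than the two secondary benzylic C–O bonds of the oxolane, pyridine poisoning widens that gap, the emerging hydrogen-bonded 2-hydroxyaryl ketone is a poor substrate for reduction, and the neutral aprotic medium leaves C2, C3 and C5 untouched.

## Compound list

1 | 3-[4-(benzyloxy)phenyl]propanoic acid | OC(=O)CCc1ccc(OCc2ccccc2)cc1 | starting material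
2 | (S)-4-benzyl-1,3-oxazolidin-2-one | O=C1N[C@@H](Cc2ccccc2)CO1 | starting material
3 | 3-[4-(benzyloxy)phenyl]propanoic pivalic anhydride | CC(C)(C)C(=O)OC(=O)CCc1ccc(OCc2ccccc2)cc1 | intermediate
4 | (S)-4-benzyl-3-{3-[4-(benzyloxy)phenyl]propanoyl}-1,3-oxazolidin-2-one | O=C(CCc1ccc(OCc2ccccc2)cc1)N1[C@@H](Cc2ccccc2)COC1=O | intermediate
5 | 2,4-bis(benzyloxy)benzaldehyde | O=Cc1ccc(OCc2ccccc2)cc1OCc1ccccc1 | starting material
6 | O-trimethylsilyl ether of the (2R,3S) anti-aldol imide | O=C(N1[C@@H](Cc2ccccc2)COC1=O)[C@H](Cc1ccc(OCc2ccccc2)cc1)[C@@H](c1ccc(OCc2ccccc2)cc1OCc1ccccc1)O[Si](C)(C)C | intermediate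
7 | (2R,3S) anti-aldol imide | O=C(N1[C@@H](Cc2ccccc2)COC1=O)[C@H](Cc1ccc(OCc2ccccc2)cc1)[C@@H](c1ccc(OCc2ccccc2)cc1OCc1ccccc1)O | intermediate
8 | 4-(benzyloxy)benzyl alcohol | OCc1ccc(OCc2ccccc2)cc1 | starting material
9 | 4-(benzyloxy)benzyl 2,2,2-trichloroacetimidate | N=C(OCc1ccc(OCc2ccccc2)cc1)C(Cl)(Cl)Cl | intermediate
10 | (2R,3S) 3-O-[4-(benzyloxy)benzyl] ether imide | O=C(N1[C@@H](Cc2ccccc2)COC1=O)[C@H](Cc1ccc(OCc2ccccc2)cc1)[C@@H](c1ccc(OCc2ccccc2)cc1OCc1ccccc1)OCc1ccc(OCc2ccccc2)cc1 | intermediate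
11 | (2R,3S)-2-[4-(benzyloxy)benzyl]-3-[2,4-bis(benzyloxy)phenyl]-3-{[4-(benzyloxy)benzyl]oxy}propanoic acid | OC(=O)[C@H](Cc1ccc(OCc2ccccc2)cc1)[C@@H](c1ccc(OCc2ccccc2)cc1OCc1ccccc1)OCc1ccc(OCc2ccccc2)cc1 | intermediate
12 | isobutyl carbonic anhydride of 11 | CC(C)COC(=O)OC(=O)[C@H](Cc1ccc(OCc2ccccc2)cc1)[C@@H](c1ccc(OCc2ccccc2)cc1OCc1ccccc1)OCc1ccc(OCc2ccccc2)cc1 | intermediate
13 | (3R,4S)-1-diazobutan-2-one from 11 | [N-]=[N+]=CC(=O)[C@H](Cc1ccc(OCc2ccccc2)cc1)[C@@H](c1ccc(OCc2ccccc2)cc1OCc1ccccc1)OCc1ccc(OCc2ccccc2)cc1 | intermediate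
14 | ketene from 13 (C4 and C5 unchanged) | O=C=C[C@H](Cc1ccc(OCc2ccccc2)cc1)[C@@H](c1ccc(OCc2ccccc2)cc1OCc1ccccc1)OCc1ccc(OCc2ccccc2)cc1 | intermediate
15 | methyl (3S,4S)-3-[4-(benzyloxy)benzyl]-4-[2,4-bis(benzyloxy)phenyl]-4-{[4-(benzyloxy)benzyl]oxy}butanoate | COC(=O)C[C@H](Cc1ccc(OCc2ccccc2)cc1)[C@@H](c1ccc(OCc2ccccc2)cc1OCc1ccccc1)OCc1ccc(OCc2ccccc2)cc1 | intermediate
16 | 2-trifluoroacetyl derivative of 15 (C3 not defined, enolised) | COC(=O)C(C(=O)C(F)(F)F)[C@H](Cc1ccc(OCc2ccccc2)cc1)[C@@H](c1ccc(OCc2ccccc2)cc1OCc1ccccc1)OCc1ccc(OCc2ccccc2)cc1 | intermediate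
17 | methyl (3S,4S)-2-diazo-3-[4-(benzyloxy)benzyl]-4-[2,4-bis(benzyloxy)phenyl]-4-{[4-(benzyloxy)benzyl]oxy}butanoate | COC(=O)C(=[N+]=[N-])[C@H](Cc1ccc(OCc2ccccc2)cc1)[C@@H](c1ccc(OCc2ccccc2)cc1OCc1ccccc1)OCc1ccc(OCc2ccccc2)cc1 | intermediate
18 | methyl (2S,3R,4S,5S)-oxolane-3-carboxylate tetrabenzyl ether (2,3-cis, 3,4-cis, 4,5-trans) | COC(=O)[C@@H]1[C@H](Cc2ccc(OCc3ccccc3)cc2)[C@@H](c2ccc(OCc3ccccc3)cc2OCc2ccccc2)O[C@@H]1c1ccc(OCc2ccccc2)cc1 | intermediate
19 | methyl (2S,3S,4S,5S)-oxolane-3-carboxylate tetrabenzyl ether (all-trans) | COC(=O)[C@H]1[C@H](Cc2ccc(OCc3ccccc3)cc2)[C@@H](c2ccc(OCc3ccccc3)cc2OCc2ccccc2)O[C@@H]1c1ccc(OCc2ccccc2)cc1 | intermediate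
20 | (2S,3S,4S,5S)-oxolane-3-carboxylic acid tetrabenzyl ether | OC(=O)[C@H]1[C@H](Cc2ccc(OCc3ccccc3)cc2)[C@@H](c2ccc(OCc3ccccc3)cc2OCc2ccccc2)O[C@@H]1c1ccc(OCc2ccccc2)cc1 | intermediate
21 | acyl imidazolide of 20 | O=C(n1ccnc1)[C@H]1[C@H](Cc2ccc(OCc3ccccc3)cc2)[C@@H](c2ccc(OCc3ccccc3)cc2OCc2ccccc2)O[C@@H]1c1ccc(OCc2ccccc2)cc1 | intermediate
22 | (2S,3S,4S,5S)-N-methoxy-N-methyloxolane-3-carboxamide tetrabenzyl ether | CON(C)C(=O)[C@H]1[C@H](Cc2ccc(OCc3ccccc3)cc2)[C@@H](c2ccc(OCc3ccccc3)cc2OCc2ccccc2)O[C@@H]1c1ccc(OCc2ccccc2)cc1 | intermediate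
23 | 4-bromoresorcinol | Oc1ccc(Br)c(O)c1 | starting material
24 | 2,4-bis(benzyloxy)-1-bromobenzene | Brc1ccc(OCc2ccccc2)cc1OCc1ccccc1 | intermediate
25 | 2,4-bis(benzyloxy)phenyllithium | [Li]c1ccc(OCc2ccccc2)cc1OCc1ccccc1 | intermediate
26 | (2S,3S,4S,5S) hexabenzyl ether of the target ketone | O=C(c1ccc(OCc2ccccc2)cc1OCc1ccccc1)[C@H]1[C@H](Cc2ccc(OCc3ccccc3)cc2)[C@@H](c2ccc(OCc3ccccc3)cc2OCc2ccccc2)O[C@@H]1c1ccc(OCc2ccccc2)cc1 | intermediate
27 | (2,4-dihydroxyphenyl)[(2S,3S,4S,5S)-5-(2,4-dihydroxyphenyl)-4-(4-hydroxybenzyl)-2-(4-hydroxyphenyl)oxolan-3-yl]methanone | O=C(c1ccc(O)cc1O)[C@H]1[C@H](Cc2ccc(O)cc2)[C@@H](c2ccc(O)cc2O)O[C@@H]1c1ccc(O)cc1 | target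

## Step count and risks

Total step count: 14.
Longest linear sequence: 12 (steps 1, 2, 4–11, 13, 14).

**Step 9.**
- What may go wrong: the 1,2-hydride migration from the tertiary C4–H may outrun insertion. The carbene may take the other diastereotopic C2–H and close a 2,5-cis ring. Full hydride transfer may fragment the ether.
- The fallback sets out from 15 and comes back at 19. It makes C2–C3 by an enolate aldol and closes the ring by ionic C–O bond formation.
- LiN(i-Pr)2 in THF at −78 °C followed by 4-(benzyloxy)benzaldehyde should give the beta-hydroxy ester F1 as a mixture of epimers at C2 and C3.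
- BF3·OEt2 in CH2Cl2 at −40 to 0 °C then ionises a benzylic C–O bond, either C2–OH or C5–OR, and both lead to the same ring. The remaining oxygen closes the oxolane, and the 4-(benzyloxy)benzyl group departs with the water that is formed.
- Both benzylic ring bonds stay reversible under the Lewis acid, so C2 and C5 should settle trans to their neighbours against the fixed C4. The methoxide treatment of step 9 settles C3.

**Step 4.**
- What may go wrong: acid may ionise the 2,4-dialkoxybenzylic C5–O bond, with loss of configuration at C5 or elimination. The imidate may also self-condense before the hindered carbinol is alkylated.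
- The fallback sets out from 7 and comes back at 11. It delivers the arylmethyl group from an acetal rather than from a cation.
- LiBH4 with one equivalent of MeOH in THF at 0 °C removes the auxiliary reductively to give the 1,3-diol F2.
- 4-(Benzyloxy)benzaldehyde dimethyl acetal with PPTS in CH2Cl2 gives the all-equatorial 1,3-dioxane F3.
- i-Bu2AlH in CH2Cl2 at −78 to 0 °C opens the acetal at the less hindered primary oxygen. This leaves the ether on the C5 oxygen in the primary alcohol F4.
- TEMPO (cat.) with PhI(OAc)2 in buffered MeCN–H2O oxidises F4 to the acid 11.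

**Step 14.**
- What may go wrong: over-reduction. Once the phenols are free they can push out O1, and the C2–O1 and C5–O1 bonds may then be hydrogenolysed. The ketone may also be reduced.
- The fallback sets out from 26 and comes back at 27. It never exposes free phenols to a reducing metal surface.
- Et3SiH with Pd(OAc)2 (cat.) and Et3N in CH2Cl2 at rt exchanges each O-benzyl group for O-SiEt3, giving the hexakis(triethylsilyl) ether F5.
- After filtration from palladium, Et3N·3HF in THF at 0 °C frees the six phenols.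

## Further compounds

F1 | step 9 | beta-hydroxy ester, aldol adduct of 15 at C3 with 4-(benzyloxy)benzaldehyde (epimers at C2 and C3) | COC(=O)C(C(O)c1ccc(OCc2ccccc2)cc1)[C@H](Cc1ccc(OCc2ccccc2)cc1)[C@@H](c1ccc(OCc2ccccc2)cc1OCc1ccccc1)OCc1ccc(OCc2ccccc2)cc1
F2 | step 4 | 1,3-diol, (1S,2S)-2-[4-(benzyloxy)benzyl]-1-[2,4-bis(benzyloxy)phenyl]propane-1,3-diol | OC[C@H](Cc1ccc(OCc2ccccc2)cc1)[C@@H](c1ccc(OCc2ccccc2)cc1OCc1ccccc1)O
F3 | step 4 | 1,3-dioxane, 2,4-cis-4,5-trans 4-(benzyloxy)benzylidene acetal of F2 | C1[C@H](Cc2ccc(OCc3ccccc3)cc2)[C@@H](c2ccc(OCc3ccccc3)cc2OCc2ccccc2)O[C@@H](c2ccc(OCc3ccccc3)cc2)O1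
F4 | step 4 | primary alcohol, (2S,3S)-2-[4-(benzyloxy)benzyl]-3-[2,4-bis(benzyloxy)phenyl]-3-{[4-(benzyloxy)benzyl]oxy}propan-1-ol | OC[C@H](Cc1ccc(OCc2ccccc2)cc1)[C@@H](c1ccc(OCc2ccccc2)cc1OCc1ccccc1)OCc1ccc(OCc2ccccc2)cc1
F5 | step 14 | hexakis(triethylsilyl) ether of 27 | O=C(c1ccc(O[Si](CC)(CC)CC)cc1O[Si](CC)(CC)CC)[C@H]1[C@H](Cc2ccc(O[Si](CC)(CC)CC)cc2)[C@@H](c2ccc(O[Si](CC)(CC)CC)cc2O[Si](CC)(CC)CC)O[C@@H]1c1ccc(O[Si](CC)(CC)CC)cc1
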